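**Retrosynthetic overview**

1. Atom numbers used below: ring A = C1 (quaternary, Me)–C2–C3–C4 (OH, iPr)–C5 (H); ring B = C1–C5–C6 (O-acyl)–C7=C8 (Me)–C9–C10.
2. Late disconnections: ester C–O (acylation), C6–H (hydroxyl-directed reduction of a C6 ketone), C4–iPr (organocerium addition to a ring-A ketone, anti to the C1 methyl), C4–C5 (aldol) and C1–C2 (enantioselective conjugate addition).
3. Enabling feature: without ring A, ring B is 3,6-dimethylcyclohepta-2,6-dienone, which has a twofold axis through C6=O. Its two β-methyl enone arms (C7=C8 and C5=C1) are identical and are tied by the C9–C10 ethano bridge, so one C2 reagent can be joined to both β-carbons at once, and one catalyst-controlled addition later breaks the symmetry.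
4. Key disconnection: C8–C9 and C1–C10, by a twofold sp2–sp3 Suzuki–Miyaura annulation of the Z,Z-bis(β-iodoenone) 5 with 1,2-diborylethane 6.
5. Ring order: ring B (step 4), then ring A (steps 5–6). Stereocentres: C1 (step 5, catalyst), C4 and C5 (step 9, substrate and equilibration), C6 (step 10, directed).

Key step: step 4

Remark: 6 is taken as a commercial reagent (otherwise it is the platinum-catalysed diboration product of ethylene), and the ligand antipode in step 5 is assumed to be the one that delivers (S)-10.

**Route**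

Step 1
Reactants: 1 prop-1-ynylmagnesium bromide (2.1 equiv); 2 ethyl formate
Product: 3 hepta-2,5-diyn-4-ol
Conditions: THF, 0 °C to 25 °C; then aq. NH4Cl
Reagents that add atoms: none
Why: Twofold Grignard addition of the alkynyl nucleophile to the formate ester (through the ynal) should give the symmetrical bis-propargylic carbinol, with no stereocentre.

Step 2
Reactants: 3 hepta-2,5-diyn-4-ol
Product: 4 hepta-2,5-diyn-4-one
Conditions: DMP (1,1,1-triacetoxy-1λ5,2-benziodoxol-3-one), CH2Cl2, 0 °C to 25 °C; used crude
Reagents that add atoms: none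
Why: Dess–Martin oxidation of the secondary alcohol under neutral conditions should give the sensitive cross-conjugated diynone without hydration or polymerisation.

Step 3
Reactants: 4 hepta-2,5-diyn-4-one
Product: 5 (2Z,5Z)-2,6-diiodohepta-2,5-dien-4-one
Conditions: NaI (2.5 equiv), glacial AcOH, 25 °C, dark
Reagents that add atoms: sodium iodide, [Na+].[I-]
Why: Conjugate hydroiodination of each ynone arm by kinetic anti addition of HI should place iodine cis to the carbonyl, which is the Z,Z geometry the ring closure needs.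

Step 4
Reactants: 5 (2Z,5Z)-2,6-diiodohepta-2,5-dien-4-one; 6 1,2-bis(4,4,5,5-tetramethyl-1,3,2-dioxaborolan-2-yl)ethane
Product: 8 3,6-dimethylcyclohepta-2,6-dien-1-one, via iodo dienone boronate 7 (not isolated)
Conditions: Pd(OAc)2 (10 mol %), RuPhos (20 mol %), K3PO4 (6 equiv), toluene/H2O 10:1, 80 °C, syringe-pump addition of 5 and 6 (final 0.01 M)
Reagents that add atoms: none
Why: Proposed new method: two sp2–sp3 Suzuki–Miyaura couplings in one pot should join both carbons of the ethane-1,2-diyl bis(boronate) to the two enone β-carbons, forming C8–C9 and C1–C10; each event is oxidative addition of zerovalent palladium into a Z-vinyl C–I bond, base-assisted transmetalation of a primary alkylboronate (the first accelerated by the neighbouring boron) and reductive elimination. The closest known reactions are B-alkyl Suzuki–Miyaura couplings of β-iodoenones, the selective coupling of vicinal bis(pinacol boronates) at the primary carbon, and annulative twofold B-alkyl couplings of dihalides with α,ω-diborylalkanes; ring closure of a vicinal bis(boronate) onto a bis(vinyl iodide) has not been shown. The seven-membered ring closes in the second event by intramolecular transmetalation and C(sp2)–C(sp3) reductive elimination from an eight-membered palladacycle. No stereocentre is formed, the product is achiral with a twofold axis, and the Z geometry of both vinyl iodides from step 3 is retained and is what holds the U-shaped divinyl ketone so that C1 and C10 are within reach. The step needs cyclisation over oligomerisation (high dilution, slow addition), coupling over β-hydride elimination and protodeboronation (bulky electron-rich RuPhos), and coupling over hydrolysis of the β-iodoenone (phosphate base, biphasic medium).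

Step 5
Reactants: 8 3,6-dimethylcyclohepta-2,6-dien-1-one; 9 [2-(1,3-dioxolan-2-yl)ethyl]magnesium bromide (1.3 equiv)
Product: 10 (6S)-6-[2-(1,3-dioxolan-2-yl)ethyl]-3,6-dimethylcyclohept-2-en-1-one
Conditions: Cu(OTf)2 (5 mol %), chiral N-mesityl-N'-(1-hydroxy-4-methylpentan-2-yl)imidazolinium hexafluorophosphate (NHC precursor, 7 mol %), Et2O, −30 °C, slow addition of 9; then aq. NH4Cl
Reagents that add atoms: none
Why: Copper-catalysed asymmetric conjugate addition of the Grignard reagent to one of the two homotopic β-methyl enone arms should set quaternary C1, with the chiral NHC ligand choosing the enantiotopic face, while the magnesium enolate formed shields the second arm from over-addition.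

Step 6
Reactants: 10 (6S)-6-[2-(1,3-dioxolan-2-yl)ethyl]-3,6-dimethylcyclohept-2-en-1-one
Product: 12 (8aS)-3-hydroxy-6,8a-dimethyl-2,3,3a,7,8,8a-hexahydroazulen-4(1H)-one (mixture at C3 and C3a), via keto aldehyde 11 (not isolated)
Conditions: 2 M HCl, THF, 25 °C; then K2CO3, MeOH, 0 °C, quenched before dehydration
Reagents that add atoms: water, O
Why: Acetal hydrolysis followed by intramolecular aldol addition of the C5 ketone enolate to the aldehyde should close ring A (C4–C5); the configurations at C4 and C5 do not matter because both centres are made planar in steps 7 and 8.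

Step 7
Reactants: 12 (8aS)-3-hydroxy-6,8a-dimethyl-2,3,3a,7,8,8a-hexahydroazulen-4(1H)-one
Product: 13 (8aS)-6,8a-dimethyl-1,2,8,8a-tetrahydroazulene-3,4(3aH,7H)-dione (expected mainly as the enol toward C6)
Conditions: DMP, CH2Cl2, 0 °C to 25 °C
Reagents that add atoms: none
Why: Dess–Martin oxidation of the β-ketol should give the 1,3-diketone, which removes the C4 and C5 stereocentres created in step 6.

Step 8
Reactants: 13 (8aS)-6,8a-dimethyl-1,2,8,8a-tetrahydroazulene-3,4(3aH,7H)-dione
Product: 14 (8aS)-4-{[tert-butyl(dimethyl)silyl]oxy}-6,8a-dimethyl-1,2,8,8a-tetrahydroazulen-3(7H)-one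
Conditions: TBSCl, imidazole, DMF, 0 °C to 25 °C
Reagents that add atoms: tert-butyldimethylsilyl chloride, CC(C)(C)[Si](C)(C)Cl
Why: O-silylation should occur on the favoured linearly conjugated enol (C5=C6, exocyclic to the cyclopentanone), masking C6 as a vinylogous silyl ester and leaving the ring-A carbonyl C4 as the only ketone.

Step 9
Reactants: 14 (8aS)-4-{[tert-butyl(dimethyl)silyl]oxy}-6,8a-dimethyl-1,2,8,8a-tetrahydroazulen-3(7H)-one; 15 isopropyllithium
Product: 17 (3R,3aR,8aS)-3-hydroxy-6,8a-dimethyl-3-(propan-2-yl)-2,3,3a,7,8,8a-hexahydroazulen-4(1H)-one, via silyl dienol ether carbinol 16 (not isolated)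
Conditions: CeCl3 (anhydrous), i-PrLi, THF, −78 °C; then AcOH, Bu4NF, THF, 0 °C to 25 °C
Reagents that add atoms: none
Why: 1,2-Addition of the organocerium reagent to C4 from the face opposite the angular C1 methyl should set C4 (hydroxyl cis to the methyl), and buffered fluoride cleavage of the silyl enol ether (a Stork–Danheiser sequence stopped before elimination) with equilibration at the epimerisable C5 should give the trans-fused ketol, in which C6 is anti to the isopropyl group and hydrogen-bonded to the C4 hydroxyl.

Step 10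
Reactants: 17 (3R,3aR,8aS)-3-hydroxy-6,8a-dimethyl-3-(propan-2-yl)-2,3,3a,7,8,8a-hexahydroazulen-4(1H)-one
Product: 18 (3R,3aS,4S,8aS)-6,8a-dimethyl-3-(propan-2-yl)-1,2,3,3a,4,7,8,8a-octahydroazulene-3,4-diol
Conditions: Me4NBH(OAc)3, MeCN/AcOH 1:1, −20 °C
Reagents that add atoms: none
Why: In this Saksena–Evans reduction the borohydride bound to the C4 oxygen should deliver hydride to the C6 carbonyl from the face of ring B that carries C4, giving the 1,3-anti diol with the new hydroxyl cis to H5 (6S) and leaving the enone C=C untouched.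

Step 11
Reactants: 18 (3R,3aS,4S,8aS)-6,8a-dimethyl-3-(propan-2-yl)-1,2,3,3a,4,7,8,8a-octahydroazulene-3,4-diol; 19 4-methoxybenzoyl chloride
Product: 20 (3R,3aS,4S,8aS)-3-hydroxy-6,8a-dimethyl-3-(propan-2-yl)-1,2,3,3a,4,7,8,8a-octahydroazulen-4-yl 4-methoxybenzoate
Conditions: Et3N, DMAP (cat.), CH2Cl2, 0 °C to 25 °C
Reagents that add atoms: none
Why: DMAP-catalysed acylation should take place only at the secondary allylic C6 hydroxyl, because the tertiary C4 hydroxyl is too hindered to react.

**Compound list**

1 | prop-1-ynylmagnesium bromide | CC#C[Mg]Br | starting material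
2 | ethyl formate | CCOC=O | starting material
3 | hepta-2,5-diyn-4-ol | CC#CC(O)C#CC | intermediate
4 | hepta-2,5-diyn-4-one | CC#CC(=O)C#CC | intermediate
5 | (2Z,5Z)-2,6-diiodohepta-2,5-dien-4-one | C/C(I)=C/C(=O)/C=C(/C)I | intermediate
6 | 1,2-bis(4,4,5,5-tetramethyl-1,3,2-dioxaborolan-2-yl)ethane | CC1(C)OB(CCB2OC(C)(C)C(C)(C)O2)OC1(C)C | starting material
7 | (2Z,5Z)-2-iodo-6-methyl-8-(4,4,5,5-tetramethyl-1,3,2-dioxaborolan-2-yl)octa-2,5-dien-4-one | C/C(I)=C/C(=O)/C=C(/C)CCB1OC(C)(C)C(C)(C)O1 | intermediate
8 | 3,6-dimethylcyclohepta-2,6-dien-1-one | CC1=CC(=O)C=C(C)CC1 | intermediate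
9 | [2-(1,3-dioxolan-2-yl)ethyl]magnesium bromide | Br[Mg]CCC1OCCO1 | starting material
10 | (6S)-6-[2-(1,3-dioxolan-2-yl)ethyl]-3,6-dimethylcyclohept-2-en-1-one | O=C1C=C(C)CC[C@@](C)(CCC2OCCO2)C1 | intermediate
11 | 3-[(1S)-1,4-dimethyl-6-oxocyclohept-4-en-1-yl]propanal | O=C1C=C(C)CC[C@@](C)(CCC=O)C1 | intermediate
12 | (8aS)-3-hydroxy-6,8a-dimethyl-2,3,3a,7,8,8a-hexahydroazulen-4(1H)-one | O=C1C=C(C)CC[C@@]2(C)CCC(O)C12 | intermediate
13 | (8aS)-6,8a-dimethyl-1,2,8,8a-tetrahydroazulene-3,4(3aH,7H)-dione | O=C1C=C(C)CC[C@@]2(C)CCC(=O)C12 | intermediate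
14 | (8aS)-4-{[tert-butyl(dimethyl)silyl]oxy}-6,8a-dimethyl-1,2,8,8a-tetrahydroazulen-3(7H)-one | CC(C)(C)[Si](C)(C)OC1=C2C(=O)CC[C@]2(C)CCC(C)=C1 | intermediate
15 | isopropyllithium | [Li]C(C)C | starting material
16 | (3R,8aS)-4-{[tert-butyl(dimethyl)silyl]oxy}-6,8a-dimethyl-3-(propan-2-yl)-1,2,3,7,8,8a-hexahydroazulen-3-ol | CC(C)(C)[Si](C)(C)OC1=C2[C@](O)(C(C)C)CC[C@]2(C)CCC(C)=C1 | intermediate
17 | (3R,3aR,8aS)-3-hydroxy-6,8a-dimethyl-3-(propan-2-yl)-2,3,3a,7,8,8a-hexahydroazulen-4(1H)-one | O=C1C=C(C)CC[C@@]2(C)CC[C@@](O)(C(C)C)[C@H]12 | intermediate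
18 | (3R,3aS,4S,8aS)-6,8a-dimethyl-3-(propan-2-yl)-1,2,3,3a,4,7,8,8a-octahydroazulene-3,4-diol | O[C@H]1C=C(C)CC[C@@]2(C)CC[C@@](O)(C(C)C)[C@H]12 | intermediate
19 | 4-methoxybenzoyl chloride | COc1ccc(C(Cl)=O)cc1 | starting material
20 | (3R,3aS,4S,8aS)-3-hydroxy-6,8a-dimethyl-3-(propan-2-yl)-1,2,3,3a,4,7,8,8a-octahydroazulen-4-yl 4-methoxybenzoate | COc1ccc(C(=O)O[C@H]2C=C(C)CC[C@@]3(C)CC[C@@](O)(C(C)C)[C@H]23)cc1 | target

**Step count and risks**

Total step count: 11. Longest linear sequence: 11 steps (1 and 2 to 20); 6, 9, 15 and 19 are purchased.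

Three steps most likely to fail:

1. Step 4 (proposed new method). The second, unactivated primary alkylboronate may transmetalate too slowly, so that oligomerisation, protodehalogenation of the remaining vinyl iodide, or hydrolytic loss of iodide from the β-iodoenone outruns ring closure. The fallback sets out from 4 and returns at 8, and makes the same two bonds by carbanion chemistry. Double Michael addition of commercial tetraethyl ethane-1,1,2,2-tetracarboxylate (a 1,2-dicarbanion equivalent; Cs2CO3, MeCN, 0 °C to 25 °C, dilute) to both ynone arms of 4 would give tetraethyl 3,7-dimethyl-5-oxocyclohepta-3,6-diene-1,1,2,2-tetracarboxylate F1. Saponification (KOH, aq. EtOH) would give 3,7-dimethyl-5-oxocyclohepta-3,6-diene-1,1,2,2-tetracarboxylic acid F2, and acidification with heating would remove all four carboxyl groups (two malonic, then two vinylogous β-keto acid decarboxylations) to give 8.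

2. Step 9. The angular methyl and the C10 methylene may not differentiate the two faces of the C4 carbonyl well enough, and the tertiary β-alkoxide may eliminate or undergo retro-aldol cleavage during desilylation. The fallback sets out from 14 and returns at 17, and fixes C4 by a directed epoxidation instead of a carbonyl addition. Addition of i-PrLi/CeCl3 as in step 9, followed by 1 M HCl (full Stork–Danheiser transposition), would erase C4 and give the cross-conjugated dienone (8aS)-6,8a-dimethyl-3-(propan-2-yl)-1,2,8,8a-tetrahydroazulen-4(7H)-one F3. Luche reduction (NaBH4, CeCl3, MeOH, −78 °C) from the face opposite the angular methyl would give (4R,8aS)-6,8a-dimethyl-3-(propan-2-yl)-1,2,4,7,8,8a-hexahydroazulen-4-ol F4. Hydroxyl-directed epoxidation (VO(acac)2, t-BuOOH) of the tetrasubstituted C4=C5 alkene syn to the C6 hydroxyl would give the C4–C5 epoxy alcohol F5 (oxirane oxygen cis to the hydroxyl and the angular methyl). DMP oxidation would give the epoxy ketone F6, and SmI2 (THF/MeOH, −78 °C) would cleave the C5–O bond to give 17 after protonation at C5.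

3. Step 6. The ketol may dehydrate to the ring-A enone, or the aldehyde enolate may attack the ketone instead, before the aldol adduct can be oxidised. The fallback sets out from 10 and returns at 13, and closes ring A by acylation instead of aldol addition and oxidation. Acetal hydrolysis (2 M HCl, THF) with isolation of 11, then Pinnick oxidation (NaClO2, NaH2PO4, 2-methylbut-2-ene), would give 3-[(1S)-1,4-dimethyl-6-oxocyclohept-4-en-1-yl]propanoic acid F7. Esterification (MeI, K2CO3, DMF) would give its methyl ester F8, and intramolecular Claisen acylation of the C5 ketone enolate (LiN(SiMe3)2, 2.2 equiv, THF, −78 °C to 0 °C) would give 13 directly.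

Further compounds
F1 | step 4 | tetraethyl 3,7-dimethyl-5-oxocyclohepta-3,6-diene-1,1,2,2-tetracarboxylate | CCOC(=O)C1(C(=O)OCC)C(C)=CC(=O)C=C(C)C1(C(=O)OCC)C(=O)OCC
F2 | step 4 | 3,7-dimethyl-5-oxocyclohepta-3,6-diene-1,1,2,2-tetracarboxylic acid | OC(=O)C1(C(O)=O)C(C)=CC(=O)C=C(C)C1(C(O)=O)C(O)=O
F3 | step 9 | (8aS)-6,8a-dimethyl-3-(propan-2-yl)-1,2,8,8a-tetrahydroazulen-4(7H)-one | O=C1C=C(C)CC[C@@]2(C)CCC(C(C)C)=C12
F4 | step 9 | (4R,8aS)-6,8a-dimethyl-3-(propan-2-yl)-1,2,4,7,8,8a-hexahydroazulen-4-ol | O[C@@H]1C=C(C)CC[C@@]2(C)CCC(C(C)C)=C12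
F5 | step 9 | 3,3a-epoxide of F4 with the oxirane oxygen cis to the C4 hydroxyl and the 8a-methyl | O[C@@H]1C=C(C)CC[C@@]2(C)CC[C@]3(C(C)C)O[C@]123
F6 | step 9 | 3,3a-epoxy ketone from oxidation of F5 | O=C1C=C(C)CC[C@@]2(C)CC[C@]3(C(C)C)O[C@]123
F7 | step 6 | 3-[(1S)-1,4-dimethyl-6-oxocyclohept-4-en-1-yl]propanoic acid | O=C1C=C(C)CC[C@@](C)(CCC(=O)O)C1
F8 | step 6 | methyl 3-[(1S)-1,4-dimethyl-6-oxocyclohept-4-en-1-yl]propanoate | O=C1C=C(C)CC[C@@](C)(CCC(=O)OC)C1
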